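1. Start from a balance: on the list of suspects, each target and each uncatalysed product costs one dissolved gas, and that gas has to come in from the gas phase.

- Sunday's: substrate 1 mM; gas phase 0.092 mM (held); free catalyst 26 µM; run made earlier
- flask: substrate 1.0 mM; gas phase 0.092 mM (held); free catalyst 13 µM; time 4.0 min

Sunday's run (percent of the substrate charged)

| time / s | target / % |
|---|---|
| 10.0 | 11.0 |
| 20.0 | 22.0 |
| 30.0 | 33.3 |
| 40.0 | 42.6 |
| 50.0 | 49.9 |

(standard deviation of a reading: 0.5 percentage points)

- at the start none of the gas is dissolved
- on the list of suspects stand: gas phase <-> dissolved gas; substrate + dissolved gas + free catalyst -> free catalyst + target; substrate + free catalyst -> spent catalyst; substrate + dissolved gas -> uncatalysed product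
- no earlier run changes the charge of free catalyst; that part of a forecast is a guess

1. how much target there is at 4.0 min, in percent of the substrate charged
2. the change that raises the amount of target at 4.0 min, in percent of the substrate charged most ("none" if none brings more than 2 percentage points) (dusk / spring / summer / none)
3. amount of target at 4.0 min, in percent of the substrate charged, after summer

- dusk: doubling the transfer coefficient of the gas phase, all else as stated
- spring: doubling the amount of free catalyst, all else as stated
- summer: doubling the saturation concentration of gas phase, all else as stated

2. Replace Sunday's curve by its mean slope. Up to 30.0 s it reaches 33.3%, which is 0.666 mM/min of target. Check the error: to 50.0 s the mean is 0.599 mM/min, lower than the first figure, and the slope read between the last two readings is 0.438 mM/min, lower again. So the curve is still bending, the mean describes the early run, and a time reckoned from it comes out short.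

3. Divide the charge by that early flow to get the gas time, the time that flow, if it held steady, takes to pay for one charge of substrate: 1.50 min for the charge of the asked flask.

4. The asked flask runs 4.0 min, longer than the gas time by a factor of 2.67. To pay for the charge, the mean flow over the run need be 0.250 mM/min, lower than Sunday's last slope, so don't plan a longer run. The open question is how the substrate splits, and my next well would get more free catalyst. That is a guess, since no earlier run changes its charge.

5. The forecast says 51%, summer as the best change, and 91% after summer: “The catalyst's life is then set by time, not by its charge.”

6. The flask gives 71.1%, and the best change is spring, worth 14 percentage points; summer gives 82.3%.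

    gas phase ⇌ dissolved gas, rate k1*(csat - [dissolved gas]) (kL = 0.156 /s)
    substrate + dissolved gas + free catalyst → free catalyst + target (k = 7.06 × 10⁷ /M²/s)
    substrate + free catalyst → spent catalyst (k = 30.2 /M/s)
    substrate + dissolved gas → uncatalysed product (k = 112 /M/s)

In this flask substrate, the limiting reagent, is down to 1.1% at 4.00 min, and 40.0 min brings 71.7%, so run length is not the reason. The shortfall lies in the step to uncatalysed product together with the transfer bottleneck, each a part of it: without that step target stands at 90.9%, and without the bottleneck at 86.9%.

7. Now take the neighbour with 4.0 mM of substrate. Its gas time is 6.01 min, longer than the run, so the early flow, if it held steady, pays for 66.6% of its charge. The simulated run has reacted 58.0%, less than that, with 42% of the substrate left, target at 5.74% and uncatalysed product at 51.6%.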